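## Retrosynthetic overview
1. The OOH goes on last, by cobalt-catalysed hydroperoxysilylation of an isopropenyl group made from the tertiary alcohol. The C6 side chain comes from 6-iodination and Suzuki coupling on the finished flavone.
2. The pyranone (ring C) is opened to an enaminone, which is a reduced isoxazole. A symmetric 2,6-dioxygenated A ring makes its closure unambiguous.
3. Key disconnection: the isoxazole and the seven-membered oxepine form together in an intramolecular nitrile oxide–alkyne [3+2] cycloaddition.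
4. The cycloaddition precursor is (3S)-2-methylhex-5-yne-2,3-diol joined to a B-ring fluoroaldehyde (SNAr, C–O of the stereocentre kept) and to an A-ring iodide (Sonogashira).
5. The only stereocentre is bought in methyl (S)-glycidate. Ring order: A and B bought, then oxepine + isoxazole, then pyranone.

Assumption: 1, 4, 7 and 16 are taken as catalogue compounds; flavone numbering (A ring C5–C8, B ring primed) is used in the names.

## Route

Step 1
Reactants: 1 5-methoxyresorcinol
Product: 2 2-iodo-5-methoxybenzene-1,3-diol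
Conditions: I2 (1.0 equiv), NaHCO3, THF–H2O, 0 °C
Reagents that add atoms: iodine, II
Why: Electrophilic aromatic iodination of the phenoxide in aqueous bicarbonate goes, as with resorcinol itself, to the carbon between the two hydroxyls, which is also para to OMe.

Step 2
Reactants: 2 2-iodo-5-methoxybenzene-1,3-diol
Product: 3 2-iodo-5-methoxy-1,3-bis(methoxymethoxy)benzene
Conditions: MOMCl (2.5 equiv), i-Pr2NEt, CH2Cl2, 0 °C to rt
Reagents that add atoms: chloromethyl methyl ether, COCCl
Why: Williamson-type O-alkylation (MOM protection) prevents benzofuran formation after the alkyne coupling and uses groups that fall off in the later acid cyclisation.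

Step 3
Reactants: 4 methyl (2S)-oxirane-2-carboxylate (methyl (S)-glycidate)
Product: 5 methyl (2S)-2-hydroxypent-4-ynoate
Conditions: HC≡CH (excess), n-BuLi (2 equiv), THF, −78 °C; BF3·OEt2 (2 equiv); then 4, −78 °C; H2O
Reagents that add atoms: lithium acetylide (made in the flask from acetylene), [Li]C#C
Why: In this Yamaguchi–Hirao alkynylation the BF3-activated epoxide is opened by SN2 at the unsubstituted C3 at −78 °C faster than the ester is attacked, so the purchased C2–O stereocentre is untouched.

Step 4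
Reactants: 5 methyl (2S)-2-hydroxypent-4-ynoate
Product: 6 (3S)-2-methylhex-5-yne-2,3-diol
Conditions: MeMgBr (4.5 equiv), THF, 0 °C to rt; H2O/NH4Cl
Reagents that add atoms: methylmagnesium bromide, C[Mg]Br
Why: Double Grignard addition to the ester builds the CMe2OH group, while the neighbouring stereocentre sits as its magnesium alkoxide and cannot enolise.

Step 5
Reactants: 6 (3S)-2-methylhex-5-yne-2,3-diol; 7 4-(benzyloxy)-2-fluorobenzaldehyde
Product: 8 4-(benzyloxy)-2-{[(3S)-2-hydroxy-2-methylhex-5-yn-3-yl]oxy}benzaldehyde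
Conditions: NaH (1.1 equiv), DMF, 0 °C; then 7, 0 to 40 °C
Reagents that add atoms: none
Why: In this SNAr (addition–elimination) ortho to the formyl group the secondary alkoxide reacts ahead of the tertiary one, and because only the aryl C–F bond breaks the configuration is retained.

Step 6
Reactants: 8 4-(benzyloxy)-2-{[(3S)-2-hydroxy-2-methylhex-5-yn-3-yl]oxy}benzaldehyde; 3 2-iodo-5-methoxy-1,3-bis(methoxymethoxy)benzene
Product: 9 4-(benzyloxy)-2-({(3S)-2-hydroxy-6-[4-methoxy-2,6-bis(methoxymethoxy)phenyl]-2-methylhex-5-yn-3-yl}oxy)benzaldehyde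
Conditions: PdCl2(PPh3)2 (5 mol %), CuI (10 mol %), Et3N–DMF, 60 °C, degassed
Reagents that add atoms: none
Why: Sonogashira coupling of the terminal alkyne with the aryl iodide tolerates the aldehyde, the tertiary alcohol and the acetal groups.

Step 7
Reactants: 9 the aryl-alkynyl aldehyde from step 6
Product: 12 (S)-isoxazole-fused 2,3-dihydro-1-benzoxepine (isoxazole C3 on the benzo ring; C4 on the ring CH2; C5 bearing the 4-methoxy-2,6-bis(methoxymethoxy)phenyl group; oxepine C2 bearing CMe2OH; 8-OBn), via aldoxime 10 (not isolated), via nitrile oxide 11 (not isolated)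
Conditions: NH2OH·HCl (1.05 equiv), NaOAc, MeOH, rt; dilute to 3 mM; PhI(OAc)2 (1.2 equiv, slow addition), 0 to 45 °C
Reagents that add atoms: hydroxylamine hydrochloride, NO.Cl
Why: Halogen-free oxidation of the oxime gives the aryl nitrile oxide, whose intramolecular 1,3-dipolar [3+2] cycloaddition to the tethered electron-rich alkyne closes the oxepine and the isoxazole (a masked 1,3-diketone) in one event, with the regiochemistry fixed by the tether and the stereocentre only a spectator.

Step 8
Reactants: 12 the isoxazole-fused benzoxepine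
Product: 14 (S)-5,4'-dihydroxy-7-methoxyflavone bridged C3–CH2–CH[C(CH3)2OH]–O–C2', via enaminone 13 (not isolated)
Conditions: H2 (3 atm), 10 % Pd/C, EtOH–THF, rt; filter; 3 M HCl, MeOH, 55 °C
Reagents that add atoms: none
Why: Hydrogenolysis cleaves the N–O and O-benzyl bonds, acid then removes both MOM groups, and one of the two equivalent A-ring phenols adds to the protonated enaminone carbon with loss of NH3 (addition–elimination cyclocondensation) to give a single flavone.

Step 9
Reactants: 14 the tertiary-alcohol oxepinoflavone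
Product: 15 the 6-iodo derivative of 14
Conditions: BnMe3N·ICl2 (1.05 equiv), CaCO3, CH2Cl2–MeOH, rt
Reagents that add atoms: benzyltrimethylammonium dichloroiodate, C[N+](C)(C)Cc1ccccc1.Cl[I-]Cl
Why: In this electrophilic aromatic iodination the A ring, with three reinforcing oxygen donors, reacts faster than the B ring, and 5-hydroxy-7-alkoxyflavones take iodine from ICl2− ortho to the free chelated 5-OH, at C6 rather than C8.

Step 10
Reactants: 15 the 6-iodoflavone; 16 (E)-3-methylbut-1-enylboronic acid pinacol ester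
Product: 17 the 6-[(E)-3-methylbut-1-enyl] derivative of 14
Conditions: Pd(dppf)Cl2 (5 mol %), K2CO3 (4 equiv), dioxane–H2O, 85 °C
Reagents that add atoms: none
Why: Suzuki–Miyaura coupling transfers the alkenyl group with retention of E geometry, at a stage that carries no allylic ether and no peroxide.

Step 11
Reactants: 17 the 6-alkenyl tertiary alcohol
Product: 19 (S)-5,4'-diacetoxy-7-methoxy-6-[(E)-3-methylbut-1-enyl]flavone bridged C3–CH2–CH[C(CH3)=CH2]–O–C2', via diacetate 18 (not isolated)
Conditions: Ac2O (6 equiv), pyridine, 40 °C; evaporate (PhMe); SOCl2 (2 equiv), pyridine, −10 to 0 °C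
Reagents that add atoms: acetic anhydride, CC(=O)OC(C)=O
Why: Peracetylation masks both phenols but not the tertiary alcohol, and the chlorosulfite E2 dehydration then takes a methyl hydrogen (as in the hydroxyisopropyl-to-isopropenyl conversion of dihydrobenzofurans), so the C–H at the stereocentre stays.

Step 12
Reactants: 19 the isopropenyl diacetate
Product: 21 CNP0171472.1 (target), via silyl peroxide 20 (not isolated)
Conditions: Co(thd)2 (10 mol %), Et3SiH (2 equiv), O2 (1 atm), ClCH2CH2Cl, rt; evaporate; K2CO3 (cat.), MeOH, 0 °C; pH 6 buffer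
Reagents that add atoms: dioxygen, O=O
Why: In this Mukaiyama–Isayama hydroperoxysilylation the cobalt hydride delivers H to the open terminal CH2 of the 1,1-disubstituted alkene faster than to the internal styrene (flanked by two ortho groups and shielded by isopropyl), the tertiary radical is trapped by O2 faster than it can expel aryloxyl, and base-catalysed methanolysis then frees the OOH and both phenols without touching the adjacent stereocentre.

## Compound list
1 | 5-methoxyresorcinol (5-methoxybenzene-1,3-diol) | COc1cc(O)cc(O)c1 | starting material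
2 | 2-iodo-5-methoxybenzene-1,3-diol | COc1cc(O)c(I)c(O)c1 | intermediate
3 | 2-iodo-5-methoxy-1,3-bis(methoxymethoxy)benzene | COCOc1cc(OC)cc(OCOC)c1I | intermediate
4 | methyl (2S)-oxirane-2-carboxylate | COC(=O)[C@@H]1CO1 | starting material
5 | methyl (2S)-2-hydroxypent-4-ynoate | C#CC[C@H](O)C(=O)OC | intermediate
6 | (3S)-2-methylhex-5-yne-2,3-diol | C#CC[C@H](O)C(C)(C)O | intermediate
7 | 4-(benzyloxy)-2-fluorobenzaldehyde | O=Cc1ccc(OCc2ccccc2)cc1F | starting material
8 | 4-(benzyloxy)-2-{[(3S)-2-hydroxy-2-methylhex-5-yn-3-yl]oxy}benzaldehyde | C#CC[C@H](Oc1cc(OCc2ccccc2)ccc1C=O)C(C)(C)O | intermediate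
9 | 4-(benzyloxy)-2-({(3S)-2-hydroxy-6-[4-methoxy-2,6-bis(methoxymethoxy)phenyl]-2-methylhex-5-yn-3-yl}oxy)benzaldehyde | COCOc1cc(OC)cc(OCOC)c1C#CC[C@H](Oc1cc(OCc2ccccc2)ccc1C=O)C(C)(C)O | intermediate
10 | (E)-aldoxime of 9, (S) | COCOc1cc(OC)cc(OCOC)c1C#CC[C@H](Oc1cc(OCc2ccccc2)ccc1/C=N/O)C(C)(C)O | intermediate
11 | aryl nitrile oxide from 10, (S) | COCOc1cc(OC)cc(OCOC)c1C#CC[C@H](Oc1cc(OCc2ccccc2)ccc1C#[N+][O-])C(C)(C)O | intermediate
12 | (S)-isoxazole fused across C4–C5 of a 2,3-dihydro-1-benzoxepine: isoxazole C3 on C5, isoxazole C5 bearing 4-methoxy-2,6-bis(methoxymethoxy)phenyl, oxepine C2 bearing C(CH3)2OH, 8-benzyloxy | COCOc1cc(OC)cc(OCOC)c1-c1onc2c1C[C@@H](C(C)(C)O)Oc1cc(OCc3ccccc3)ccc1-2 | intermediate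
13 | (S)-5-amino-8-hydroxy-2-(2-hydroxypropan-2-yl)-2,3-dihydro-1-benzoxepin-4-yl 4-methoxy-2,6-bis(methoxymethoxy)phenyl ketone (enaminone) | COCOc1cc(OC)cc(OCOC)c1C(=O)C1=C(N)c2ccc(O)cc2O[C@H](C(C)(C)O)C1 | intermediate
14 | (S)-5,4'-dihydroxy-7-methoxyflavone with the bridge C3–CH2–CH[C(CH3)2OH]–O–C2' (seven-membered oxepine) | COc1cc2oc3c(c(=O)c2c(O)c1)C[C@@H](C(C)(C)O)Oc1cc(O)ccc1-3 | intermediate
15 | 6-iodo derivative of 14, (S) | COc1cc2oc3c(c(=O)c2c(O)c1I)C[C@@H](C(C)(C)O)Oc1cc(O)ccc1-3 | intermediate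
16 | (E)-3-methylbut-1-enylboronic acid pinacol ester | CC(C)/C=C/B1OC(C)(C)C(C)(C)O1 | starting material
17 | 6-[(E)-3-methylbut-1-enyl] derivative of 14, (S) | COc1cc2oc3c(c(=O)c2c(O)c1/C=C/C(C)C)C[C@@H](C(C)(C)O)Oc1cc(O)ccc1-3 | intermediate
18 | 5,4'-di-O-acetate of 17, (S) | COc1cc2oc3c(c(=O)c2c(OC(C)=O)c1/C=C/C(C)C)C[C@@H](C(C)(C)O)Oc1cc(OC(C)=O)ccc1-3 | intermediate
19 | 5,4'-di-O-acetate with isopropenyl in place of C(CH3)2OH, (S) | COc1cc2oc3c(c(=O)c2c(OC(C)=O)c1/C=C/C(C)C)C[C@@H](C(C)=C)Oc1cc(OC(C)=O)ccc1-3 | intermediate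
20 | 5,4'-di-O-acetate bearing C(CH3)2OOSiEt3, (S) | COc1cc2oc3c(c(=O)c2c(OC(C)=O)c1/C=C/C(C)C)C[C@@H](C(C)(C)OO[Si](CC)(CC)CC)Oc1cc(OC(C)=O)ccc1-3 | intermediate
21 | CNP0171472.1: (S)-5,4'-dihydroxy-7-methoxy-6-[(E)-3-methylbut-1-enyl]flavone with the bridge C3–CH2–CH[C(CH3)2OOH]–O–C2' | COc1cc2oc3c(c(=O)c2c(O)c1/C=C/C(C)C)C[C@@H](C(C)(C)OO)Oc1cc(O)ccc1-3 | target

## Step count and risks
Total steps: 12. Longest linear sequence: 10 (steps 3–12, from 4).

**Step 5 (SNAr).** A hindered secondary alkoxide must attack a fluoroarene whose activating aldehyde is weakened by the para alkoxy group. Hydride transfer to the aldehyde or alkyne side reactions may win. The fallback sets out from 6 and comes back at 8, and it makes the ether by two inversions instead of an SNAr.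
- The secondary hydroxyl of 6 is mesylated selectively (MsCl, Et3N, CH2Cl2, −20 °C) to (3S)-2-hydroxy-2-methylhex-5-yn-3-yl methanesulfonate F1.
- K2CO3 in MeOH closes it with inversion to (3R)-2,2-dimethyl-3-(prop-2-yn-1-yl)oxirane F2.
- The caesium phenoxide of purchased 4-(benzyloxy)-2-hydroxybenzaldehyde (Cs2CO3, DMF, 90 °C) opens F2 at the less substituted carbon with a second inversion. This gives 8 with net retention.

**Step 9 (iodination).** The free resorcinol-type B ring, or C8, may compete with C6. The fallback sets out from 14 and comes back at 17, and it switches the B ring off electronically.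
- One equivalent of Ac2O in pyridine at 0 °C acetylates only the non-chelated phenol, giving the 4'-O-acetate of 14 F3.
- The same ICl2− reagent now finds only the A ring and gives the 6-iodo-4'-O-acetate F4.
- The aqueous-carbonate Suzuki coupling with 16 couples F4 and hydrolyses the aryl acetate in the same operation, giving 17.

**Step 12 (peroxidation).** The styrene may also accept hydrogen from the cobalt hydride. The fallback sets out from 15 and comes back at 20, and it brings the styrene in only after the peroxide.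
- 15 is peracetylated to the 5,4'-di-O-acetate of 15 F5 and dehydrated as in step 11 to the 6-iodo isopropenyl diacetate F6, which has no second alkene.
- F6 is hydroperoxysilylated (Co(thd)2, Et3SiH, O2) to the 6-iodo triethylsilyl peroxide diacetate F7.
- A base-free and phosphine-free Stille coupling (PdCl2(MeCN)2, DMF, 40 °C) joins F7 to (E)-tributyl(3-methylbut-1-enyl)stannane F8, made from 3-methylbut-1-yne and Bu3SnH (AIBN, 80 °C). This gives 20, which is methanolysed as in step 12.

## Further compounds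
F1 | step 5 | (3S)-2-hydroxy-2-methylhex-5-yn-3-yl methanesulfonate | C#CC[C@H](OS(C)(=O)=O)C(C)(C)O
F2 | step 5 | (3R)-2,2-dimethyl-3-(prop-2-yn-1-yl)oxirane | C#CC[C@H]1OC1(C)C
F3 | step 9 | 4'-O-acetate of 14, (S) | COc1cc2oc3c(c(=O)c2c(O)c1)C[C@@H](C(C)(C)O)Oc1cc(OC(C)=O)ccc1-3
F4 | step 9 | 6-iodo-4'-O-acetate of 14, (S) | COc1cc2oc3c(c(=O)c2c(O)c1I)C[C@@H](C(C)(C)O)Oc1cc(OC(C)=O)ccc1-3
F5 | step 12 | 5,4'-di-O-acetate of 15, (S) | COc1cc2oc3c(c(=O)c2c(OC(C)=O)c1I)C[C@@H](C(C)(C)O)Oc1cc(OC(C)=O)ccc1-3
F6 | step 12 | 6-iodo isopropenyl 5,4'-diacetate, (S) | COc1cc2oc3c(c(=O)c2c(OC(C)=O)c1I)C[C@@H](C(C)=C)Oc1cc(OC(C)=O)ccc1-3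
F7 | step 12 | 6-iodo triethylsilyl peroxide 5,4'-diacetate, (S) | COc1cc2oc3c(c(=O)c2c(OC(C)=O)c1I)C[C@@H](C(C)(C)OO[Si](CC)(CC)CC)Oc1cc(OC(C)=O)ccc1-3
F8 | step 12 | (E)-tributyl(3-methylbut-1-enyl)stannane | CCCC[Sn](CCCC)(CCCC)/C=C/C(C)C
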